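The route rests on cutting the C8–C8' fusion bond shared by the γ-lactone and the tetrahydrofuran of the cis-fused 3,7-dioxabicyclo[3.3.0]octan-2-one, together with the benzylic C7–O and C7'–O bonds, each para to a phenolic oxygen: the imprint of an 8–8' phenoxyl radical coupling followed by quinone methide trapping. One oxidative operation joins C8 to C8', closes the tetrahydrofuran and the lactone, expels the chiral auxiliary and sets all four stereocentres. Its precursors are (E)-3,5-dibenzyloxy-4-hydroxycinnamyl alcohol and an (E)-caffeoyl imide of (S)-4-benzyloxazolidin-2-one with a free para phenol, a meta benzyl ether and a removable bromine at C5'. One hydrogenolysis then gives the target.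

Key step: step 10

**Remarks on the chemistry (assumptions and design decisions)**

- Locants follow lignan numbering: C7, C8, C9 are the pyrogallol-bearing lactone carbinol, the fusion CH that carries the ether CH2, and that CH2. C7', C8', C9' are the catechol-bearing ether carbinol, the fusion CH that carries the carbonyl, and the lactone carbonyl.
- The target SMILES corresponds to (7S,8R,7'S,8'S), which is (1S,4S,5R,8S) in bicyclo numbering. The rings are cis-fused and both aryl groups lie on the convex face (H7/H8 trans, H7'/H8' trans).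
- Auxiliary antipode: in the magnesium chelate of the imide (carbonyls syn, enoyl unit s-cis) the C4 benzyl group of the (S)-oxazolidinone covers the Re face of C8'. Bond formation on the Si face gives the 8'S centre of the target, so the (S)-auxiliary is the matched one. The unchelated rotamer would expose the other face, so the magnesium salt is used in stoichiometric amount.
- Blocking group: a 3-alkoxy-4-hydroxycinnamoyl radical with an open C5' position couples largely through that carbon. A bromine at C5' closes this channel, hinders coupling at the phenolic oxygen, and leaves in the final hydrogenolysis.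
- C7 cannot be fixed by a convex-face argument, because the bicycle does not yet exist when oxygen reaches C7. The route relies instead on delivery of water from the imide-bound magnesium on the C8' side.
- Monoalkylation of 3,4-dihydroxybenzaldehyde with one equivalent of weak base goes to the para oxygen. The meta ether needed here is reached through the dianion.
- Fragment A starts at the aldehyde oxidation level (commercial 3,4,5-trihydroxybenzaldehyde), which avoids an ester-to-aldehyde redox detour. The para benzyl group is removed at the cinnamate stage.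
- Mg(NTf2)2 denotes magnesium bis(trifluoromethanesulfonyl)imide, Mg[N(SO2CF3)2]2.

**Route**

Step 1
Reactants: 1 3,4,5-trihydroxybenzaldehyde
Product: 2 3,4,5-tris(benzyloxy)benzaldehyde
Conditions: BnBr (3.5 equiv), K2CO3 (4 equiv), DMF, 60 °C, N2
Reagents that add atoms: benzyl bromide, BrCc1ccccc1
Why: Williamson ether synthesis alkylates all three phenoxides under standard carbonate conditions, and the aldehyde is inert.

Step 2
Reactants: 2 3,4,5-tris(benzyloxy)benzaldehyde
Product: 3 ethyl (E)-3-[3,4,5-tris(benzyloxy)phenyl]prop-2-enoate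
Conditions: Ph3P=CHCO2Et (1.2 equiv), toluene, 90 °C
Reagents that add atoms: ethyl (triphenylphosphoranylidene)acetate, CCOC(=O)C=P(c1ccccc1)(c1ccccc1)c1ccccc1
Why: Wittig olefination with a stabilised ylide should give the (E)-cinnamate selectively.

Step 3
Reactants: 3 ethyl (E)-3-[3,4,5-tris(benzyloxy)phenyl]prop-2-enoate
Product: 4 ethyl (E)-3-[3,5-bis(benzyloxy)-4-hydroxyphenyl]prop-2-enoate
Conditions: BCl3 (1.2 equiv), C6HMe5 (3 equiv), CH2Cl2, −78 °C; then H2O
Reagents that add atoms: none
Why: Lewis-acid cleavage of an aryl benzyl ether with a cation scavenger should occur only at the central oxygen of the 1,2,3-trialkoxyarene, which is twisted out of conjugation, most basic, and leaves as the phenoxide para to the acrylate, while pentamethylbenzene traps the benzyl cation.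

Step 4
Reactants: 4 ethyl (E)-3-[3,5-bis(benzyloxy)-4-hydroxyphenyl]prop-2-enoate
Product: 5 (E)-3-[3,5-bis(benzyloxy)-4-hydroxyphenyl]prop-2-en-1-ol
Conditions: i-Bu2AlH (4 equiv), toluene, −78 → 0 °C; then aq. potassium sodium tartrate (KNaC4H4O6)
Reagents that add atoms: none
Why: 1,2-reduction of the α,β-unsaturated ester by the aluminium hydride, the standard access to 4-hydroxycinnamyl alcohols from their cinnamates, carries the phenol as its aluminium phenoxide and leaves alkene and benzyl ethers untouched.

Step 5
Reactants: 6 3,4-dihydroxybenzaldehyde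
Product: 7 3-(benzyloxy)-4-hydroxybenzaldehyde
Conditions: NaH (2.2 equiv), DMSO, 20 °C; BnCl (1.0 equiv); then aq. HCl
Reagents that add atoms: benzyl chloride, ClCc1ccccc1
Why: Regioselective Williamson alkylation through the dianion works because the 4-phenoxide is delocalised into the aldehyde, so the more nucleophilic 3-phenoxide takes the single equivalent of benzyl chloride.

Step 6
Reactants: 7 3-(benzyloxy)-4-hydroxybenzaldehyde
Product: 8 3-(benzyloxy)-5-bromo-4-hydroxybenzaldehyde
Conditions: Br2 (1.05 equiv), NaOAc (1.2 equiv), AcOH, 20 °C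
Reagents that add atoms: bromine, BrBr
Why: Electrophilic aromatic bromination goes to C5, the only open position ortho to the free hydroxyl and meta to the formyl group, as in the bromination of vanillin.

Step 7
Reactants: 9 (S)-4-benzyl-1,3-oxazolidin-2-one
Product: 10 (S)-4-benzyl-3-(2-bromoacetyl)-1,3-oxazolidin-2-one
Conditions: n-BuLi (1.0 equiv), THF, −78 °C; BrCH2COBr (1.1 equiv), −78 → 0 °C
Reagents that add atoms: bromoacetyl bromide, O=C(Br)CBr
Why: N-acylation of the lithiated oxazolidinone by the acyl bromide is faster than displacement at the CH2Br carbon, and the stereocentre is not involved.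

Step 8
Reactants: 10 (S)-4-benzyl-3-(2-bromoacetyl)-1,3-oxazolidin-2-one
Product: 12 (S)-4-benzyl-3-[(triphenylphosphoranylidene)acetyl]-1,3-oxazolidin-2-one, via phosphonium bromide 11 (not isolated)
Conditions: PPh3 (1.05 equiv), CH2Cl2, 20 °C; then aq. Na2CO3, 0 °C
Reagents that add atoms: triphenylphosphine, c1ccc(cc1)P(c1ccccc1)c1ccccc1
Why: SN2 quaternisation of the phosphine by the α-bromo imide followed by deprotonation of the acidic phosphonium salt with cold carbonate should give the imide-stabilised ylide without cleaving the imide.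

Step 9
Reactants: 8 3-(benzyloxy)-5-bromo-4-hydroxybenzaldehyde; 12 (S)-4-benzyl-3-[(triphenylphosphoranylidene)acetyl]-1,3-oxazolidin-2-one
Product: 13 (S)-4-benzyl-3-[(E)-3-(3-benzyloxy-5-bromo-4-hydroxyphenyl)prop-2-enoyl]-1,3-oxazolidin-2-one
Conditions: 12 (1.2 equiv), toluene, 90 °C
Reagents that add atoms: none
Why: Wittig olefination with a stabilised ylide needs no base, tolerates the free phenol, and should give the (E)-enoyl imide directly.

Step 10
Reactants: 13 (S)-4-benzyl-3-[(E)-3-(3-benzyloxy-5-bromo-4-hydroxyphenyl)prop-2-enoyl]-1,3-oxazolidin-2-one; 5 (E)-3-[3,5-bis(benzyloxy)-4-hydroxyphenyl]prop-2-en-1-ol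
Product: 17 (1S,4S,5R,8S)-8-[3-(benzyloxy)-5-bromo-4-hydroxyphenyl]-4-[3,5-bis(benzyloxy)-4-hydroxyphenyl]-3,7-dioxabicyclo[3.3.0]octan-2-one, via bis-quinone methide 14 (not isolated), via oxolane quinone methide 15 (not isolated), via hydroxy imide 16 (not isolated)
Conditions: 13 (1.5 equiv) premixed with Mg(NTf2)2 (1.6 equiv), Ag2O (1.3 equiv), H2O (5 equiv), CH2Cl2/acetone 9:1, −20 °C, 5 added over 6 h, then 0 °C
Reagents that add atoms: water, O
Why: Proposed new method: Ag2O converts both para phenols into phenoxyl radicals with spin density at C8 and C8'; their combination gives bis-quinone methide 14, the C9 hydroxyl adds to C7' (5-exo-trig oxa-conjugate addition that closes the tetrahydrofuran and rearomatises the bromocatechol ring), magnesium-bound water adds to C7, and the new C7 carbinol attacks the chelated exocyclic imide carbonyl (5-exo-trig acyl substitution that closes the lactone and releases oxazolidinone 9). The closest known reaction types are the racemic Ag2O, FeCl3 or peroxidase 8-8' cross-couplings of hydroxycinnamates with hydroxycinnamyl alcohols, the Lewis-acid-chelated oxazolidinone control of radical reactions at the α-carbon of N-acyloxazolidinones, and the spontaneous lactonisation of γ-hydroxy N-acyloxazolidinones. C8' is set by the auxiliary: in the magnesium chelate (syn carbonyls, s-cis enoyl unit) the benzyl group at C4 of the (S)-oxazolidinone covers the Re face of C8', so C8 should bond to the Si face, which corresponds to the required 8'S centre. C8 is set relative to C8' in the radical combination, which for 8-8' coupling is expected to favour the pairing that can form a cis-fused bicycle, while the other pairing cannot lactonise and should remain as a separable monocyclic hydroxy imide; C7' is set in the oxolane closure, the aryl group taking the position trans to the C8' acyl group. C7 is set by oxygen delivery from the imide-bound magnesium on the C8' side of the quinone methide in its A(1,3)-relaxed rotamer (H8 in the plane of the ring), which places the pyrogallol ring exo in the lactone. The step needs cross- over homo-coupling and 8-8' over 8-5 and 8-O-4 coupling: the first should be secured by the unequal oxidation potentials of the two phenols combined with slow addition of the more oxidisable alcohol 5 to excess imide 13, the second by the bromine at C5' and the ortho substituents flanking both phenolic oxygens.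

Step 11
Reactants: 17 (1S,4S,5R,8S)-8-[3-(benzyloxy)-5-bromo-4-hydroxyphenyl]-4-[3,5-bis(benzyloxy)-4-hydroxyphenyl]-3,7-dioxabicyclo[3.3.0]octan-2-one
Product: 18 (1S,4S,5R,8S)-8-(3,4-dihydroxyphenyl)-4-(3,4,5-trihydroxyphenyl)-3,7-dioxabicyclo[3.3.0]octan-2-one
Conditions: H2 (1 atm), 10% Pd/C, NaOAc (1.5 equiv), THF/EtOH 4:1, 20 °C, stopped at full conversion, filtered under argon
Reagents that add atoms: none
Why: Heterogeneous palladium-catalysed hydrogenolysis should cleave the three aryl benzyl ethers and the aryl bromide (acetate buffering the HBr) faster than the dialkyl-type benzylic C–O bonds of the lactone and the oxolane, and no stereocentre is touched.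

**Compound list**

1 | 3,4,5-trihydroxybenzaldehyde | O=Cc1cc(O)c(O)c(O)c1 | starting material
2 | 3,4,5-tris(benzyloxy)benzaldehyde | O=Cc1cc(OCc2ccccc2)c(OCc2ccccc2)c(OCc2ccccc2)c1 | intermediate
3 | ethyl (E)-3-[3,4,5-tris(benzyloxy)phenyl]prop-2-enoate | CCOC(=O)/C=C/c1cc(OCc2ccccc2)c(OCc2ccccc2)c(OCc2ccccc2)c1 | intermediate
4 | ethyl (E)-3-[3,5-bis(benzyloxy)-4-hydroxyphenyl]prop-2-enoate | CCOC(=O)/C=C/c1cc(OCc2ccccc2)c(O)c(OCc2ccccc2)c1 | intermediate
5 | (E)-3-[3,5-bis(benzyloxy)-4-hydroxyphenyl]prop-2-en-1-ol (key-step precursor) | OC/C=C/c1cc(OCc2ccccc2)c(O)c(OCc2ccccc2)c1 | intermediate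
6 | 3,4-dihydroxybenzaldehyde | O=Cc1ccc(O)c(O)c1 | starting material
7 | 3-(benzyloxy)-4-hydroxybenzaldehyde | O=Cc1ccc(O)c(OCc2ccccc2)c1 | intermediate
8 | 3-(benzyloxy)-5-bromo-4-hydroxybenzaldehyde | O=Cc1cc(Br)c(O)c(OCc2ccccc2)c1 | intermediate
9 | (S)-4-benzyl-1,3-oxazolidin-2-one | O=C1OC[C@H](Cc2ccccc2)N1 | starting material
10 | (S)-4-benzyl-3-(2-bromoacetyl)-1,3-oxazolidin-2-one | O=C(CBr)N1C(=O)OC[C@@H]1Cc1ccccc1 | intermediate
11 | {2-[(S)-4-benzyl-2-oxo-1,3-oxazolidin-3-yl]-2-oxoethyl}triphenylphosphonium bromide | [Br-].O=C(C[P+](c1ccccc1)(c1ccccc1)c1ccccc1)N1C(=O)OC[C@@H]1Cc1ccccc1 | intermediate (not isolated)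
12 | (S)-4-benzyl-3-[(triphenylphosphoranylidene)acetyl]-1,3-oxazolidin-2-one | O=C(C=P(c1ccccc1)(c1ccccc1)c1ccccc1)N1C(=O)OC[C@@H]1Cc1ccccc1 | intermediate
13 | (S)-4-benzyl-3-[(E)-3-(3-benzyloxy-5-bromo-4-hydroxyphenyl)prop-2-enoyl]-1,3-oxazolidin-2-one (key-step precursor) | O=C(/C=C/c1cc(Br)c(O)c(OCc2ccccc2)c1)N1C(=O)OC[C@@H]1Cc1ccccc1 | intermediate
14 | bis-quinone methide: (4S)-4-benzyl-3-[2-{(3-benzyloxy-5-bromo-4-oxocyclohexa-2,5-dien-1-ylidene)methyl}-3-{[3,5-bis(benzyloxy)-4-oxocyclohexa-2,5-dien-1-ylidene]methyl}-4-hydroxybutanoyl]-1,3-oxazolidin-2-one; butanoyl C2 (C8') and C3 (C8) configured as in 17, geometry of the bromo-substituted exocyclic alkene undefined | O=C1C(OCc2ccccc2)=CC(=C[C@@H](CO)[C@@H](C=C2C=C(Br)C(=O)C(OCc3ccccc3)=C2)C(=O)N2C(=O)OC[C@@H]2Cc2ccccc2)C=C1OCc1ccccc1 | intermediate (not isolated)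
15 | oxolane quinone methide: (4S)-4-benzyl-3-{[2-(3-benzyloxy-5-bromo-4-hydroxyphenyl)-4-{[3,5-bis(benzyloxy)-4-oxocyclohexa-2,5-dien-1-ylidene]methyl}oxolan-3-yl]carbonyl}-1,3-oxazolidin-2-one; aryl at oxolane C2 trans to the acyl group at C3, acyl group cis to the C4 substituent, absolute configuration as in 17 | O=C1C(OCc2ccccc2)=CC(=C[C@H]2CO[C@H](c3cc(Br)c(O)c(OCc4ccccc4)c3)[C@H]2C(=O)N2C(=O)OC[C@@H]2Cc2ccccc2)C=C1OCc1ccccc1 | intermediate (not isolated)
16 | hydroxy imide: (4S)-4-benzyl-3-{[2-(3-benzyloxy-5-bromo-4-hydroxyphenyl)-4-{[3,5-bis(benzyloxy)-4-hydroxyphenyl](hydroxy)methyl}oxolan-3-yl]carbonyl}-1,3-oxazolidin-2-one; C7, C8, C8' and C7' configured as in 17 | O[C@H](c1cc(OCc2ccccc2)c(O)c(OCc2ccccc2)c1)[C@H]1CO[C@H](c2cc(Br)c(O)c(OCc3ccccc3)c2)[C@H]1C(=O)N1C(=O)OC[C@@H]1Cc1ccccc1 | intermediate (not isolated)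
17 | (1S,4S,5R,8S)-8-[3-(benzyloxy)-5-bromo-4-hydroxyphenyl]-4-[3,5-bis(benzyloxy)-4-hydroxyphenyl]-3,7-dioxabicyclo[3.3.0]octan-2-one (key-step product; cis-fused, both aryl groups exo) | O=C1O[C@H](c2cc(OCc3ccccc3)c(O)c(OCc3ccccc3)c2)[C@H]2CO[C@H](c3cc(Br)c(O)c(OCc4ccccc4)c3)[C@@H]12 | intermediate
18 | (1S,4S,5R,8S)-8-(3,4-dihydroxyphenyl)-4-(3,4,5-trihydroxyphenyl)-3,7-dioxabicyclo[3.3.0]octan-2-one, (7S,8R,7'S,8'S) in lignan numbering | O=C1O[C@H](c2cc(O)c(O)c(O)c2)[C@H]2CO[C@H](c3ccc(O)c(O)c3)[C@@H]12 | target

**Step count and risk**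

Total step count: 11. Longest linear sequence: 6 steps (steps 1, 2, 3, 4, 10, 11).

Steps most likely to fail:

1. Step 10 (proposed new method).
   - What may go wrong: homo-coupling of either phenol or coupling through a phenolic oxygen may outrun the 8–8' cross-coupling. Reaction through the unchelated imide rotamer may erode or reverse facial selectivity at C8'. The radicals may pair with the topicity that cannot lactonise. Hydration at C7 may occur without delivery from the metal, giving the endo-aryl epimer. The product phenols may be over-oxidised.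
   - Fallback (known chemistry): it sets out from aldehyde 8, uses alcohol 5, and returns at 17. Knoevenagel–Doebner condensation of 8 with malonic acid (pyridine, catalytic piperidine, 90 °C) should give (E)-3-[3-(benzyloxy)-5-bromo-4-hydroxyphenyl]prop-2-enoic acid F1. Co-oxidation of F1 with 5 (Ag2O in CH2Cl2/acetone, or FeCl3·6H2O in aqueous acetone) is the established racemic 8–8' cross-coupling of a hydroxycinnamic acid with a hydroxycinnamyl alcohol. Here the carboxyl group itself captures the C7 quinone methide intramolecularly, so 17 should form together with its mirror image, (1R,4R,5S,8R)-8-[3-(benzyloxy)-5-bromo-4-hydroxyphenyl]-4-[3,5-bis(benzyloxy)-4-hydroxyphenyl]-3,7-dioxabicyclo[3.3.0]octan-2-one F2. Preparative chromatography on a chiral stationary phase then separates the enantiomers and delivers 17.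

2. Step 11.
   - What may go wrong: hydrogenolysis of the benzylic C7–O lactone bond or the C7'–O ether bond may keep pace with debenzylation and debromination. The free pyrogallol may be oxidised by air during isolation.
   - Fallback: it sets out from 17 and returns at 18, separating the two tasks and avoiding hydrogen gas on a metal surface. Homogeneous hydrodebromination with formate (Pd(PPh3)4 catalyst, HCO2Na, DMF, 80 °C) should give (1S,4S,5R,8S)-8-[3-(benzyloxy)-4-hydroxyphenyl]-4-[3,5-bis(benzyloxy)-4-hydroxyphenyl]-3,7-dioxabicyclo[3.3.0]octan-2-one F3. Non-reductive debenzylation of F3 (BCl3, pentamethylbenzene, CH2Cl2, −78 °C) then gives 18.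

3. Step 3.
   - What may go wrong: a second benzyl group may be lost, cleavage may occur at a flanking instead of the central oxygen, or the Lewis acid may be consumed by the ester.
   - Fallback: it sets out from 1 and returns at 4, differentiating the para oxygen at the start by its higher acidity. Allylation of 1 with one equivalent of allyl bromide (KHCO3, DMF, 40 °C) should give 4-(allyloxy)-3,5-dihydroxybenzaldehyde F4. Benzylation (BnBr, K2CO3, DMF) gives 4-(allyloxy)-3,5-bis(benzyloxy)benzaldehyde F5. Wittig olefination as in step 2 gives ethyl (E)-3-[4-(allyloxy)-3,5-bis(benzyloxy)phenyl]prop-2-enoate F6. Palladium-catalysed allyl transfer to morpholine (Pd(PPh3)4 catalyst, morpholine, THF, 20 °C) then frees the para phenol and gives 4.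

**Further compounds**

F1 | step 10 | (E)-3-[3-(benzyloxy)-5-bromo-4-hydroxyphenyl]prop-2-enoic acid | OC(=O)/C=C/c1cc(Br)c(O)c(OCc2ccccc2)c1
F2 | step 10 | (1R,4R,5S,8R)-8-[3-(benzyloxy)-5-bromo-4-hydroxyphenyl]-4-[3,5-bis(benzyloxy)-4-hydroxyphenyl]-3,7-dioxabicyclo[3.3.0]octan-2-one (enantiomer of 17) | O=C1O[C@@H](c2cc(OCc3ccccc3)c(O)c(OCc3ccccc3)c2)[C@@H]2CO[C@@H](c3cc(Br)c(O)c(OCc4ccccc4)c3)[C@H]12
F3 | step 11 | (1S,4S,5R,8S)-8-[3-(benzyloxy)-4-hydroxyphenyl]-4-[3,5-bis(benzyloxy)-4-hydroxyphenyl]-3,7-dioxabicyclo[3.3.0]octan-2-one | O=C1O[C@H](c2cc(OCc3ccccc3)c(O)c(OCc3ccccc3)c2)[C@H]2CO[C@H](c3ccc(O)c(OCc4ccccc4)c3)[C@@H]12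
F4 | step 3 | 4-(allyloxy)-3,5-dihydroxybenzaldehyde | C=CCOc1c(O)cc(C=O)cc1O
F5 | step 3 | 4-(allyloxy)-3,5-bis(benzyloxy)benzaldehyde | C=CCOc1c(OCc2ccccc2)cc(C=O)cc1OCc1ccccc1
F6 | step 3 | ethyl (E)-3-[4-(allyloxy)-3,5-bis(benzyloxy)phenyl]prop-2-enoate | CCOC(=O)/C=C/c1cc(OCc2ccccc2)c(OCC=C)c(OCc2ccccc2)c1
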